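**Retrosynthetic overview**

- Ring A carries the CH2CH2 bridge at C1, the two 4-hydroxybenzyl groups at C2 and C6, the oxygens at C3 and C5, and H at C4. Its C2–C6 chain, with both benzyl arms, is C2–C6 of a symmetrical 1,7-diarylheptane-3,5-dione.
- Only C1 and the two bridge carbons are missing. They come from the ester carbon and the Cα/Cβ of a ring-B cinnamate, so ring A (the only ring made) is closed by acylation (C1–C2) and aldol aromatisation (C1–C6).
- The dione comes from twofold γ-benzylation of acetylacetone. The cinnamate comes from 4-bromosalicylaldehyde by O-benzylation, aryl Grignard addition, ionic reduction and Heck reaction.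
- After the annulation: bis-O-methylation, one hydrogenation (alkene plus three benzyl ethers), and thiolate mono-demethylation of the symmetrical dimethoxy ring.

Key step: step 6

Remark: the target has no stereocentre and is achiral, so no enantiocontrol is needed; the only stereo-element on the way is the (E)-alkene of 11–15, which is removed in step 8. Grignard reagent 7 is taken as the commercial THF solution.

**Step 1**
Reactants: 1 acetylacetone; 2 4-(benzyloxy)benzyl bromide (2 equiv in two portions)
Product: 4 1,7-bis[4-(benzyloxy)phenyl]heptane-3,5-dione, via mono-benzylated dione 3 (not isolated)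
Conditions: LDA (2.1 equiv), THF, 0 °C; 2 (1.0 equiv); LDA (1.05 equiv), 0 °C; 2 (1.05 equiv), 0 °C → rt; aq HCl
Reagents that add atoms: none
Why: Hauser-type γ-alkylation of a β-diketone dianion, run twice in one flask: the terminal carbanion is the most nucleophilic site, and the third equivalent of LDA should re-form the dianion at the remaining methyl group rather than at the already substituted methylene.

**Step 2**
Reactants: 5 4-bromo-2-hydroxybenzaldehyde
Product: 6 2-(benzyloxy)-4-bromobenzaldehyde
Conditions: BnBr, K2CO3, DMF, rt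
Reagents that add atoms: benzyl bromide, BrCc1ccccc1
Why: Williamson etherification of an acidic salicylaldehyde phenol; the aldehyde and the aryl bromide are inert to carbonate.

**Step 3**
Reactants: 6 2-(benzyloxy)-4-bromobenzaldehyde; 7 4-(benzyloxy)phenylmagnesium bromide
Product: 8 [2-(benzyloxy)-4-bromophenyl][4-(benzyloxy)phenyl]methanol (racemic)
Conditions: 7 (1.1 equiv), THF, −20 → 0 °C; aq NH4Cl
Reagents that add atoms: none
Why: Grignard addition to the aldehyde; an aryl bromide does not exchange with an arylmagnesium bromide at this temperature, and the racemic carbinol centre is removed in step 4.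

**Step 4**
Reactants: 8 [2-(benzyloxy)-4-bromophenyl][4-(benzyloxy)phenyl]methanol
Product: 9 2-(benzyloxy)-1-[4-(benzyloxy)benzyl]-4-bromobenzene
Conditions: Et3SiH (3 equiv), TFA, CH2Cl2, 0 °C
Reagents that add atoms: none
Why: ionic hydrogenation: the benzhydryl cation, stabilised by the para- and ortho-alkoxy groups, forms readily and is trapped by hydride from the silane, while the benzyl ethers and the aryl bromide should survive the short cold acid exposure.

**Step 5**
Reactants: 9 2-(benzyloxy)-1-[4-(benzyloxy)benzyl]-4-bromobenzene; 10 methyl acrylate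
Product: 11 methyl (E)-3-{3-(benzyloxy)-4-[4-(benzyloxy)benzyl]phenyl}acrylate
Conditions: Pd(OAc)2 (5 mol%), P(o-tol)3 (10 mol%), Et3N, DMF, 100 °C, sealed tube
Reagents that add atoms: none
Why: Mizoroki–Heck reaction of an aryl bromide with an acrylate; syn-insertion and syn-β-hydride elimination should give the (E)-cinnamate.

**Step 6**
Reactants: 4 1,7-bis[4-(benzyloxy)phenyl]heptane-3,5-dione (2.1 equiv, excess recoverable); 11 methyl (E)-3-{3-(benzyloxy)-4-[4-(benzyloxy)benzyl]phenyl}acrylate
Product: 14 4,6-bis[4-(benzyloxy)benzyl]-5-[(E)-2-{3-(benzyloxy)-4-[4-(benzyloxy)benzyl]phenyl}ethenyl]benzene-1,3-diol, via styryl triketone 12 (not isolated), via cyclic aldol 13 (not isolated)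
Conditions: 4, LDA (4.2 equiv), THF, −78 → 0 °C; 11 (1.0 equiv) in THF, −78 → 0 °C; then degassed 1 M KOH in MeOH/H2O, rt → 40 °C, Ar; aq HCl to pH 3–4
Reagents that add atoms: none
Why: LDA converts 4 into its dianion, whose terminal carbanion (dione C2) attacks the ester carbonyl of 11 in a Claisen-type acylation to give triketone 12 (ring bond C1–C2), the second equivalent of dianion taking up the acidic proton of the product. In aqueous KOH the other terminal methylene (dione C6) is enolised and adds to the cinnamoyl ketone in a 6-(enolendo)-exo-trig aldol to give 13 (ring bond C1–C6), which loses water and tautomerises to resorcinol 14. The closest known chemistry is the γ-acylation of β-diketone dianions with esters followed by the base-mediated aldol aromatisation of 2,4,6-triketones to orcinol-type resorcinols, here run in one flask. No stereocentre is set: the sp3 centres of 12 and 13 vanish on aromatisation and the alkene stays E. The step needs 1,2-attack on the cinnamate instead of conjugate addition, which the hard dilithio carbanion, the low temperature and the absence of free LDA should favour. It also needs carbon aldol closure instead of γ-pyrone or oxa-Michael closure, which is served by the basic medium, by the cinnamoyl ketone having no enolisable CH2 (only one six-ring aldol is possible), and by aromatisation being the only irreversible exit; the symmetry of 4 removes any regiochemical choice.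

**Step 7**
Reactants: 14 the resorcinol stilbene from step 6
Product: 15 1,5-dimethoxy-2,4-bis[4-(benzyloxy)benzyl]-3-[(E)-2-{3-(benzyloxy)-4-[4-(benzyloxy)benzyl]phenyl}ethenyl]benzene
Conditions: MeI (4 equiv), K2CO3, acetone, reflux
Reagents that add atoms: iodomethane, CI
Why: Williamson O-methylation of both equivalent phenols; exhaustive methylation avoids the statistical problem of differentiating the two homotopic hydroxyl groups at this stage.

**Step 8**
Reactants: 15 the dimethoxy stilbene from step 7
Product: 16 5-{2-[2,6-bis(4-hydroxybenzyl)-3,5-dimethoxyphenyl]ethyl}-2-(4-hydroxybenzyl)phenol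
Conditions: H2 (1 atm), 10% Pd/C, THF/MeOH, rt
Reagents that add atoms: none
Why: catalytic hydrogenation saturates the stilbene alkene and hydrogenolyses the three aryl benzyl ethers in one operation, while diarylmethane C–C bonds and aryl methyl ethers are inert under these conditions.

**Step 9**
Reactants: 16 the dimethoxy triphenol from step 8
Product: 17 3-{2-[3-hydroxy-4-(4-hydroxybenzyl)phenyl]ethyl}-2,4-bis(4-hydroxybenzyl)-5-methoxyphenol (target, CNP0207338.0)
Conditions: NaSEt (8 equiv), DMF, 130 °C, Ar; 1 M HCl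
Reagents that add atoms: none
Why: SN2 O-demethylation by thiolate; the two methoxy groups are equivalent by symmetry, and once one is cleaved the resulting ring-A phenoxide deactivates the second, so the reaction should stop at the mono-methyl ether (the three other phenols only consume thiolate as base).

**Compound list**

1 | acetylacetone | CC(=O)CC(C)=O | starting material
2 | 4-(benzyloxy)benzyl bromide | BrCc1ccc(OCc2ccccc2)cc1 | starting material
3 | 6-[4-(benzyloxy)phenyl]hexane-2,4-dione (present as its lithium enolate) | CC(=O)CC(=O)CCc1ccc(OCc2ccccc2)cc1 | intermediate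
4 | 1,7-bis[4-(benzyloxy)phenyl]heptane-3,5-dione | O=C(CCc1ccc(OCc2ccccc2)cc1)CC(=O)CCc1ccc(OCc2ccccc2)cc1 | intermediate
5 | 4-bromo-2-hydroxybenzaldehyde | O=Cc1ccc(Br)cc1O | starting material
6 | 2-(benzyloxy)-4-bromobenzaldehyde | O=Cc1ccc(Br)cc1OCc1ccccc1 | intermediate
7 | 4-(benzyloxy)phenylmagnesium bromide | Br[Mg]c1ccc(OCc2ccccc2)cc1 | starting material
8 | [2-(benzyloxy)-4-bromophenyl][4-(benzyloxy)phenyl]methanol (racemic) | OC(c1ccc(OCc2ccccc2)cc1)c1ccc(Br)cc1OCc1ccccc1 | intermediate
9 | 2-(benzyloxy)-1-[4-(benzyloxy)benzyl]-4-bromobenzene | Brc1ccc(Cc2ccc(OCc3ccccc3)cc2)c(OCc2ccccc2)c1 | intermediate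
10 | methyl acrylate | C=CC(=O)OC | starting material
11 | methyl (E)-3-{3-(benzyloxy)-4-[4-(benzyloxy)benzyl]phenyl}acrylate | COC(=O)/C=C/c1ccc(Cc2ccc(OCc3ccccc3)cc2)c(OCc2ccccc2)c1 | intermediate
12 | (E)-4-[4-(benzyloxy)benzyl]-1-{3-(benzyloxy)-4-[4-(benzyloxy)benzyl]phenyl}-9-[4-(benzyloxy)phenyl]non-1-ene-3,5,7-trione (racemic, enolised) | O=C(/C=C/c1ccc(Cc2ccc(OCc3ccccc3)cc2)c(OCc2ccccc2)c1)C(Cc1ccc(OCc2ccccc2)cc1)C(=O)CC(=O)CCc1ccc(OCc2ccccc2)cc1 | intermediate
13 | 4,6-bis[4-(benzyloxy)benzyl]-5-hydroxy-5-[(E)-2-{3-(benzyloxy)-4-[4-(benzyloxy)benzyl]phenyl}ethenyl]cyclohexane-1,3-dione (diastereomer mixture) | OC1(/C=C/c2ccc(Cc3ccc(OCc4ccccc4)cc3)c(OCc3ccccc3)c2)C(Cc2ccc(OCc3ccccc3)cc2)C(=O)CC(=O)C1Cc1ccc(OCc2ccccc2)cc1 | intermediate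
14 | 4,6-bis[4-(benzyloxy)benzyl]-5-[(E)-2-{3-(benzyloxy)-4-[4-(benzyloxy)benzyl]phenyl}ethenyl]benzene-1,3-diol | Oc1cc(O)c(Cc2ccc(OCc3ccccc3)cc2)c(/C=C/c2ccc(Cc3ccc(OCc4ccccc4)cc3)c(OCc3ccccc3)c2)c1Cc1ccc(OCc2ccccc2)cc1 | intermediate
15 | 1,5-dimethoxy-2,4-bis[4-(benzyloxy)benzyl]-3-[(E)-2-{3-(benzyloxy)-4-[4-(benzyloxy)benzyl]phenyl}ethenyl]benzene | COc1cc(OC)c(Cc2ccc(OCc3ccccc3)cc2)c(/C=C/c2ccc(Cc3ccc(OCc4ccccc4)cc3)c(OCc3ccccc3)c2)c1Cc1ccc(OCc2ccccc2)cc1 | intermediate
16 | 5-{2-[2,6-bis(4-hydroxybenzyl)-3,5-dimethoxyphenyl]ethyl}-2-(4-hydroxybenzyl)phenol | COc1cc(OC)c(Cc2ccc(O)cc2)c(CCc2ccc(Cc3ccc(O)cc3)c(O)c2)c1Cc1ccc(O)cc1 | intermediate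
17 | 3-{2-[3-hydroxy-4-(4-hydroxybenzyl)phenyl]ethyl}-2,4-bis(4-hydroxybenzyl)-5-methoxyphenol | COc1cc(O)c(Cc2ccc(O)cc2)c(CCc2ccc(Cc3ccc(O)cc3)c(O)c2)c1Cc1ccc(O)cc1 | target

**Step count**

Total steps: 9. Longest linear sequence: 8 steps (steps 2–9, from 5); the dione arm joins after one step.

**Steps most likely to fail**

1. Step 6. The dianion may add to the cinnamate in the conjugate sense instead of acylating it. In the hydroxide stage the α-substituted diketone may undergo retro-Claisen cleavage, or close through oxygen (pyrone or oxa-Michael) faster than the unactivated terminal methylene closes through carbon. Fallback: build ring A by cross-coupling instead of annulation, setting out from aryl bromide 9 (with bromide 2) and returning at 15. Commercial 3,5-dimethoxybenzaldehyde F1 would be dibrominated with NBS (2.2 equiv, MeCN) at the two positions para to a methoxy group to give 2,6-dibromo-3,5-dimethoxybenzaldehyde F2. Twofold Negishi coupling (Pd(OAc)2/SPhos, THF, 60 °C) with 4-(benzyloxy)benzylzinc bromide F3, made from 2 and zinc dust/LiCl, would give 2,6-bis[4-(benzyloxy)benzyl]-3,5-dimethoxybenzaldehyde F4. Wittig methylenation with methylenetriphenylphosphorane F5 (from Ph3PCH3Br and KOtBu in THF) would give 2,4-bis[4-(benzyloxy)benzyl]-1,5-dimethoxy-3-vinylbenzene F6. A Heck reaction of F6 with 9 (Pd(OAc)2, P(o-tol)3, Et3N, DMF, 110 °C) would deliver 15, which continues with steps 8 and 9.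

2. Step 1. Proton exchange between the mono-benzylated enolate and unreacted dianion may lead to double alkylation at one terminus or alkylation at the central carbon, and the second deprotonation may not be fully selective for the methyl group. Fallback: a curcuminoid route from 1 that returns at 4. Acetylacetone 1, as its boron complex (B2O3, B(OnBu)3, n-BuNH2, EtOAc, 80 °C; then dilute HCl), would condense at both methyl groups with commercial 4-(benzyloxy)benzaldehyde F7 to give (1E,6E)-1,7-bis[4-(benzyloxy)phenyl]hepta-1,6-diene-3,5-dione F8. Its two conjugated C=C bonds would then be hydrogenated with sulfide-poisoned Pd/C (H2 1 atm, Pd/C, Ph2S, EtOAc), which should leave the aryl benzyl ethers intact, to give 4.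

3. Step 9. The demethylation may run on to the fully demethylated resorcinol, or stall because the poly-phenoxide is poorly soluble or air-sensitive at high temperature. Fallback: differentiate the two oxygens by methylation instead of demethylation, setting out from 14 and returning at 17. Resorcinol 14 would be mono-methylated statistically (MeI 1.0 equiv, K2CO3, acetone, rt) to give 4,6-bis[4-(benzyloxy)benzyl]-5-[(E)-2-{3-(benzyloxy)-4-[4-(benzyloxy)benzyl]phenyl}ethenyl]-3-methoxyphenol F9; recovered 14 would be recycled and the dimethyl ether 15 fed into the main route. Hydrogenation of F9 (H2, Pd/C, THF/MeOH) would give 17 directly.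

**Further compounds**

F1 | step 6 | 3,5-dimethoxybenzaldehyde (commercial starting material) | COc1cc(OC)cc(C=O)c1
F2 | step 6 | 2,6-dibromo-3,5-dimethoxybenzaldehyde | COc1cc(OC)c(Br)c(C=O)c1Br
F3 | step 6 | 4-(benzyloxy)benzylzinc bromide | Br[Zn]Cc1ccc(OCc2ccccc2)cc1
F4 | step 6 | 2,6-bis[4-(benzyloxy)benzyl]-3,5-dimethoxybenzaldehyde | COc1cc(OC)c(Cc2ccc(OCc3ccccc3)cc2)c(C=O)c1Cc1ccc(OCc2ccccc2)cc1
F5 | step 6 | methylenetriphenylphosphorane (formed in the flask) | C=P(c1ccccc1)(c1ccccc1)c1ccccc1
F6 | step 6 | 2,4-bis[4-(benzyloxy)benzyl]-1,5-dimethoxy-3-vinylbenzene | COc1cc(OC)c(Cc2ccc(OCc3ccccc3)cc2)c(C=C)c1Cc1ccc(OCc2ccccc2)cc1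
F7 | step 1 | 4-(benzyloxy)benzaldehyde (commercial starting material) | O=Cc1ccc(OCc2ccccc2)cc1
F8 | step 1 | (1E,6E)-1,7-bis[4-(benzyloxy)phenyl]hepta-1,6-diene-3,5-dione | O=C(/C=C/c1ccc(OCc2ccccc2)cc1)CC(=O)/C=C/c1ccc(OCc2ccccc2)cc1
F9 | step 9 | 4,6-bis[4-(benzyloxy)benzyl]-5-[(E)-2-{3-(benzyloxy)-4-[4-(benzyloxy)benzyl]phenyl}ethenyl]-3-methoxyphenol | COc1cc(O)c(Cc2ccc(OCc3ccccc3)cc2)c(/C=C/c2ccc(Cc3ccc(OCc4ccccc4)cc3)c(OCc3ccccc3)c2)c1Cc1ccc(OCc2ccccc2)cc1
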